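**Plan**

- Retrosynthesis: cut the aryl ether bond O1–C8a and the C3=C4 olefin of the pyran ring, then the C2'=C3' enoate olefin of the chain (Wittig). This leaves a farnesol-derived tertiary vinyl carbinol, a 2-fluorobenzaldehyde and an α-homoprenyl ester ylide.
- Enabling feature: C4 is a benzylic CH ortho to the ether carbon C8a. Carried as a formyl group it activates C8a–F for SNAr by the hindered tertiary alkoxide; once methylenated it is the styrene partner for the vinyl group (C3) on C2, and the six-membered pyran closes by metathesis.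
- Forward order: chain first (farnesyl acetate → trisnor aldehyde → Wittig), then epoxidation and reductive opening to the carbinol; arene made separately; fragment union and pyran closure in one flask; the phenol is unveiled from a bromide last. The benzene ring is bought; the pyran is the only ring made.
- Stereochemistry: C2 comes from Sharpless asymmetric epoxidation (L-(+)-diethyl tartrate) and its C–O bond is never broken afterwards. The E olefins come from farnesol and from the stabilised Wittig; the cis C3=C4 is fixed by ring size.
- Helpers removed later: the formyl oxygen (lost in the methylenation) and the bromine para to fluorine (SNAr activator and latent 6-OH).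

Key step: step 11

Remark on the chemistry: 2H-chromenes can racemise by reversible electrocyclic ring opening on heating or irradiation, so from step 11 on the material is kept at or below 80 °C and away from light.

**Step 1**
Reactants: 1 (2E,6E)-farnesyl acetate
Product: 2 (2E,6E)-10-bromo-11-hydroxy-3,7,11-trimethyldodeca-2,6-dien-1-yl acetate (racemic at C10)
Conditions: NBS, THF/H2O, 0 °C
Reagents that add atoms: N-bromosuccinimide, O=C1CCC(=O)N1Br; water, O
Why: Electrophilic bromohydrin formation should take place at the terminal trisubstituted olefin (most exposed in aqueous medium; the 2,3-olefin is deactivated by the allylic acetate), with water opening the bromonium ion at the tertiary carbon; the new centre is racemic and is destroyed in step 3.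

**Step 2**
Reactants: 2 bromohydrin acetate
Product: 3 (2E,6E)-9-(3,3-dimethyloxiran-2-yl)-3,7-dimethylnona-2,6-dien-1-ol (racemic)
Conditions: K2CO3, MeOH, 20 °C
Reagents that add atoms: none
Why: Carbonate in methanol closes the bromohydrin to the epoxide (intramolecular Williamson displacement) and removes the acetate by transesterification.

**Step 3**
Reactants: 3 epoxy alcohol
Product: 4 (4E,8E)-10-hydroxy-4,8-dimethyldeca-4,8-dienal
Conditions: H5IO6, THF/H2O, 0 °C
Reagents that add atoms: none
Why: Periodic acid hydrolyses the epoxide in situ (water enters at the tertiary carbon, so the aldehyde keeps the former epoxide oxygen) and cleaves the glycol (Malaprade cleavage) to the aldehyde and acetone without touching the olefins or the allylic alcohol.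

**Step 4**
Reactants: 5 methyl (triphenyl-λ5-phosphanylidene)acetate; 6 5-bromo-2-methylpent-2-ene
Product: 8 methyl 6-methyl-2-(triphenyl-λ5-phosphanylidene)hept-5-enoate, via phosphonium bromide 7 (not isolated)
Conditions: NaI (cat.), MeCN, reflux; then 2 M NaOH, CH2Cl2, 0 °C
Reagents that add atoms: none
Why: C-alkylation of the ester-stabilised ylide by the primary bromide (iodide catalysis) gives the phosphonium salt, which aqueous hydroxide deprotonates to the α-substituted stabilised ylide.

**Step 5**
Reactants: 4 hydroxy aldehyde; 8 α-homoprenyl ylide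
Product: 9 methyl (2E,6E,10E)-12-hydroxy-6,10-dimethyl-2-(4-methylpent-3-en-1-yl)dodeca-2,6,10-trienoate
Conditions: toluene, 60 °C
Reagents that add atoms: none
Why: Wittig reaction of an α-substituted ester-stabilised ylide with an aliphatic aldehyde should place the ester trans to the β-alkyl chain (E enoate), and the free primary alcohol is tolerated.

**Step 6**
Reactants: 9 allylic alcohol
Product: 10 methyl (2E,6E)-9-[(2S,3S)-3-(hydroxymethyl)-2-methyloxiran-2-yl]-6-methyl-2-(4-methylpent-3-en-1-yl)nona-2,6-dienoate
Conditions: Ti(OiPr)4 (cat.), L-(+)-diethyl tartrate (cat.), t-BuOOH, 4 Å molecular sieves, CH2Cl2, −20 °C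
Reagents that add atoms: tert-butyl hydroperoxide, CC(C)(C)OO
Why: Sharpless asymmetric epoxidation acts only on the olefin of the allylic alcohol, and with L-(+)-diethyl tartrate an (E)-3-methylalk-2-en-1-ol should give the (2S,3S)-epoxy alcohol, which fixes the quaternary C–O centre that becomes C2 of the chromene.

**Step 7**
Reactants: 10 epoxy alcohol
Product: 11 methyl (2E,6E)-9-[(2S,3R)-3-(iodomethyl)-2-methyloxiran-2-yl]-6-methyl-2-(4-methylpent-3-en-1-yl)nona-2,6-dienoate (same spatial arrangement as 10; the descriptor changes by priority only)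
Conditions: I2, PPh3, imidazole, CH2Cl2, 0 °C
Reagents that add atoms: iodine, II
Why: Appel-type iodination replaces the primary hydroxyl by SN2 at CH2 and leaves the epoxide and both stereocentres untouched.

**Step 8**
Reactants: 11 epoxy iodide
Product: 12 methyl (2E,6E,10S)-10-hydroxy-6,10-dimethyl-2-(4-methylpent-3-en-1-yl)dodeca-2,6,11-trienoate
Conditions: Zn dust, AcOH, EtOH, 25 °C
Reagents that add atoms: none
Why: Zinc inserts into the C–I bond and the organozinc opens the neighbouring epoxide by β-elimination (reductive epoxide opening) to the tertiary vinyl carbinol; the C–O bond at the quaternary carbon is not broken, so the configuration is retained.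

**Step 9**
Reactants: 13 1-fluoro-2,3-dimethylbenzene
Product: 14 1-bromo-4-fluoro-2,3-dimethylbenzene
Conditions: Br2, Fe powder (cat.), CH2Cl2, 0 °C
Reagents that add atoms: bromine, BrBr
Why: Electrophilic aromatic bromination should go to the position para to fluorine and ortho to the 3-methyl group, which both substituents activate.

**Step 10**
Reactants: 14 bromofluoroxylene
Product: 15 5-bromo-2-fluoro-3,4-dimethylbenzaldehyde
Conditions: LDA, THF, −78 °C; DMF; then 1 M HCl
Reagents that add atoms: N,N-dimethylformamide, CN(C)C=O
Why: Directed ortho-lithiation removes the one hydrogen ortho to fluorine (far more acidic than the one next to bromine), and the aryllithium is formylated by DMF at low temperature, where loss of LiF and halogen migration are slow.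

**Step 11**
Reactants: 12 tertiary vinyl carbinol; 15 fluoro aldehyde
Product: 18 methyl (2E,6E)-9-[(2S)-6-bromo-2,7,8-trimethyl-2H-chromen-2-yl]-6-methyl-2-(4-methylpent-3-en-1-yl)nona-2,6-dienoate, via aryl ether aldehyde 16 (not isolated), via styrenyl diene 17 (not isolated)
Conditions: (i) KH (1.0 equiv) added to 12 + 15, 18-crown-6 (cat.), THF, 0 → 25 °C; (ii) Ph3P=CH2 (1.0 equiv, from Ph3PCH3Br and KOtBu), THF, 0 °C; (iii) toluene, second-generation Grubbs catalyst RuCl2(=CHPh)(PCy3)(H2IMes) (5 mol%), 45 °C, dark
Reagents that add atoms: none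
Why: In stage one the potassium alkoxide of 12, made in the presence of 15, adds to the C–F carbon to give a Meisenheimer anion that the ortho-formyl group stabilises and that loses fluoride (SNAr; closest known type: etherification of 2-fluorobenzaldehydes by tertiary alkoxides), which forms O1–C8a. In stage two the formyl oxygen, having served as activator, is exchanged for CH2 (Wittig methylenation), and in stage three a ruthenium alkylidene formed at one vinyl group adds to the other ([2+2], then cycloreversion with loss of ethene; closest known type: ring-closing metathesis of 2-vinylaryl allyl ethers to 2H-chromenes), which forms C3=C4. The only ring closed is the six-membered pyran, closed by olefin metathesis between two monosubstituted olefins, so the new endocyclic olefin is necessarily cis. No stereocentre is created: C2 is the carbinol carbon of 12, only its O–H bond is broken, and the configuration from step 6 is retained. Site selectivity in the substitution rests on fluorine being the only halogen ortho to the formyl group and the far better leaving group in addition–elimination (bromine is meta to it), and O-arylation is favoured over ester exchange or γ-deprotonation of the enoate by trapping the alkoxide as it forms at 0 °C. Selectivity in the metathesis rests on the inertness of the three trisubstituted olefins of the chain under conditions that turn over terminal olefins.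

**Step 12**
Reactants: 18 bromochromene ester
Product: 19 (2E,6E)-9-[(2S)-6-hydroxy-2,7,8-trimethyl-2H-chromen-2-yl]-6-methyl-2-(4-methylpent-3-en-1-yl)nona-2,6-dienoic acid
Conditions: Pd2(dba)3 (cat.), 2-(di-tert-butylphosphino)-3,6-dimethoxy-2',4',6'-triisopropylbiphenyl (cat.), KOH, 1,4-dioxane/H2O, 80 °C, argon, dark; then 1 M HCl to pH 4, 0 °C
Reagents that add atoms: potassium hydroxide, [K+].[OH-]
Why: Pd-catalysed C–O coupling of the aryl bromide with hydroxide (zerovalent palladium with a bulky biaryl dialkylphosphine) should give the phenoxide while the same hydroxide saponifies the methyl ester; C2 is not involved and acidification frees phenol and acid.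

**Compound list**

1 | (2E,6E)-farnesyl acetate | CC(C)=CCC/C(C)=C/CC/C(C)=C/COC(C)=O | starting material
2 | (2E,6E)-10-bromo-11-hydroxy-3,7,11-trimethyldodeca-2,6-dien-1-yl acetate (racemic) | CC(C)(O)C(Br)CC/C(C)=C/CC/C(C)=C/COC(C)=O | intermediate
3 | (2E,6E)-9-(3,3-dimethyloxiran-2-yl)-3,7-dimethylnona-2,6-dien-1-ol (racemic) | CC1(C)OC1CC/C(C)=C/CC/C(C)=C/CO | intermediate
4 | (4E,8E)-10-hydroxy-4,8-dimethyldeca-4,8-dienal | O=CCC/C(C)=C/CC/C(C)=C/CO | intermediate
5 | methyl (triphenyl-λ5-phosphanylidene)acetate | COC(=O)C=P(c1ccccc1)(c1ccccc1)c1ccccc1 | starting material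
6 | 5-bromo-2-methylpent-2-ene | CC(C)=CCCBr | starting material
7 | (1-methoxy-6-methyl-1-oxohept-5-en-2-yl)triphenylphosphonium bromide | COC(=O)C(CCC=C(C)C)[P+](c1ccccc1)(c1ccccc1)c1ccccc1.[Br-] | intermediate (not isolated)
8 | methyl 6-methyl-2-(triphenyl-λ5-phosphanylidene)hept-5-enoate | COC(=O)C(CCC=C(C)C)=P(c1ccccc1)(c1ccccc1)c1ccccc1 | intermediate
9 | methyl (2E,6E,10E)-12-hydroxy-6,10-dimethyl-2-(4-methylpent-3-en-1-yl)dodeca-2,6,10-trienoate | CC(C)=CCC/C(=C\CC/C(C)=C/CC/C(C)=C/CO)C(=O)OC | intermediate
10 | methyl (2E,6E)-9-[(2S,3S)-3-(hydroxymethyl)-2-methyloxiran-2-yl]-6-methyl-2-(4-methylpent-3-en-1-yl)nona-2,6-dienoate | CC(C)=CCC/C(=C\CC/C(C)=C/CC[C@]1(C)O[C@H]1CO)C(=O)OC | intermediate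
11 | methyl (2E,6E)-9-[(2S,3R)-3-(iodomethyl)-2-methyloxiran-2-yl]-6-methyl-2-(4-methylpent-3-en-1-yl)nona-2,6-dienoate | CC(C)=CCC/C(=C\CC/C(C)=C/CC[C@]1(C)O[C@H]1CI)C(=O)OC | intermediate
12 | methyl (2E,6E,10S)-10-hydroxy-6,10-dimethyl-2-(4-methylpent-3-en-1-yl)dodeca-2,6,11-trienoate | CC(C)=CCC/C(=C\CC/C(C)=C/CC[C@](C)(O)C=C)C(=O)OC | intermediate
13 | 1-fluoro-2,3-dimethylbenzene | Cc1cccc(F)c1C | starting material
14 | 1-bromo-4-fluoro-2,3-dimethylbenzene | Cc1c(Br)ccc(F)c1C | intermediate
15 | 5-bromo-2-fluoro-3,4-dimethylbenzaldehyde | O=Cc1cc(Br)c(C)c(C)c1F | intermediate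
16 | methyl (2E,6E,10S)-10-(4-bromo-2-formyl-5,6-dimethylphenoxy)-6,10-dimethyl-2-(4-methylpent-3-en-1-yl)dodeca-2,6,11-trienoate | CC(C)=CCC/C(=C\CC/C(C)=C/CC[C@](C)(Oc1c(C=O)cc(Br)c(C)c1C)C=C)C(=O)OC | intermediate (not isolated)
17 | methyl (2E,6E,10S)-10-(4-bromo-2-ethenyl-5,6-dimethylphenoxy)-6,10-dimethyl-2-(4-methylpent-3-en-1-yl)dodeca-2,6,11-trienoate | CC(C)=CCC/C(=C\CC/C(C)=C/CC[C@](C)(Oc1c(C=C)cc(Br)c(C)c1C)C=C)C(=O)OC | intermediate (not isolated)
18 | methyl (2E,6E)-9-[(2S)-6-bromo-2,7,8-trimethyl-2H-chromen-2-yl]-6-methyl-2-(4-methylpent-3-en-1-yl)nona-2,6-dienoate | CC(C)=CCC/C(=C\CC/C(C)=C/CC[C@@]1(C)C=Cc2cc(Br)c(C)c(C)c2O1)C(=O)OC | intermediate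
19 | (2E,6E)-9-[(2S)-6-hydroxy-2,7,8-trimethyl-2H-chromen-2-yl]-6-methyl-2-(4-methylpent-3-en-1-yl)nona-2,6-dienoic acid | CC(C)=CCC/C(=C\CC/C(C)=C/CC[C@@]1(C)C=Cc2cc(O)c(C)c(C)c2O1)C(=O)O | target

**Totals**

Total step count: 12. Longest linear sequence: 9 steps (1, 2, 3, 5, 6, 7, 8, 11, 12).

**Steps most likely to fail**

Step 11. The intermolecular SNAr may stall at the doubly flanked C–F carbon. The alkoxide may instead deprotonate the enoate at its γ-positions, exchange with the methyl ester or add to the formyl group. Residual base or ylide may also deactivate the ruthenium catalyst in the telescoped sequence. The fallback sets out from 9 and 15 and comes back at 16, making the aryl–O–C2 linkage from the other side by forming O–C2 under catalyst control. Compound 15 would be converted by KOH in DMSO/H2O into 5-bromo-2-hydroxy-3,4-dimethylbenzaldehyde F1. The primary allylic alcohol 9 would be converted with ClCO2Me and pyridine into methyl (2E,6E,10E)-12-[(methoxycarbonyl)oxy]-6,10-dimethyl-2-(4-methylpent-3-en-1-yl)dodeca-2,6,10-trienoate F2. The two would be joined by Pd-catalysed asymmetric allylic etherification (Tsuji–Trost type: Pd2(dba)3 and N,N'-(cyclohexane-1,2-diyl)bis[2-(diphenylphosphino)benzamide], CH2Cl2, 20 °C). This reaction type is known to give the branched tertiary aryl ether from 3,3-disubstituted allyl carbonates. The ligand enantiomer that gives the S ether would have to be assigned on the first run. From 16, methylenation and ring-closing metathesis would be run as two separate operations to 18; steps 6 to 8 are then not needed.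

Step 12. The hot basic medium may erode the configuration at C2 (electrocyclic ring opening of the electron-rich chromene phenoxide), oxidise the product phenoxide, or arylate it a second time. The fallback sets out from 18 and comes back at 19, bringing in the oxygen through boron. Miyaura borylation (B2pin2, PdCl2(dppf), KOAc, 1,4-dioxane, 70 °C) would give methyl (2E,6E)-6-methyl-2-(4-methylpent-3-en-1-yl)-9-[(2S)-2,7,8-trimethyl-6-(4,4,5,5-tetramethyl-1,3,2-dioxaborolan-2-yl)-2H-chromen-2-yl]nona-2,6-dienoate F3. Oxidation with NaBO3·4H2O in THF/H2O at 20 °C would give methyl (2E,6E)-9-[(2S)-6-hydroxy-2,7,8-trimethyl-2H-chromen-2-yl]-6-methyl-2-(4-methylpent-3-en-1-yl)nona-2,6-dienoate F4. LiOH in THF/MeOH/H2O at 20 °C under argon would then give 19.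

Step 4. C-alkylation of the stabilised ylide by an unactivated homoallylic bromide may be too slow, and elimination of HBr from 6 may compete. The fallback sets out from 6 (and 4) and comes back at 9, introducing the α-substituent at the phosphonate stage. Trimethyl phosphonoacetate would be deprotonated (NaH, DMF) and alkylated with 6 to methyl 2-(dimethoxyphosphoryl)-6-methylhept-5-enoate F5. Horner–Wadsworth–Emmons reaction of F5 with 4 (LiCl, DBU, MeCN) would give 9 directly; the olefin isomers would have to be separated.

**Further compounds**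

F1 | step 11 | 5-bromo-2-hydroxy-3,4-dimethylbenzaldehyde | O=Cc1cc(Br)c(C)c(C)c1O
F2 | step 11 | methyl (2E,6E,10E)-12-[(methoxycarbonyl)oxy]-6,10-dimethyl-2-(4-methylpent-3-en-1-yl)dodeca-2,6,10-trienoate | CC(C)=CCC/C(=C\CC/C(C)=C/CC/C(C)=C/COC(=O)OC)C(=O)OC
F3 | step 12 | methyl (2E,6E)-6-methyl-2-(4-methylpent-3-en-1-yl)-9-[(2S)-2,7,8-trimethyl-6-(4,4,5,5-tetramethyl-1,3,2-dioxaborolan-2-yl)-2H-chromen-2-yl]nona-2,6-dienoate | CC(C)=CCC/C(=C\CC/C(C)=C/CC[C@@]1(C)C=Cc2cc(B3OC(C)(C)C(C)(C)O3)c(C)c(C)c2O1)C(=O)OC
F4 | step 12 | methyl (2E,6E)-9-[(2S)-6-hydroxy-2,7,8-trimethyl-2H-chromen-2-yl]-6-methyl-2-(4-methylpent-3-en-1-yl)nona-2,6-dienoate | CC(C)=CCC/C(=C\CC/C(C)=C/CC[C@@]1(C)C=Cc2cc(O)c(C)c(C)c2O1)C(=O)OC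
F5 | step 4 | methyl 2-(dimethoxyphosphoryl)-6-methylhept-5-enoate | COC(=O)C(CCC=C(C)C)P(=O)(OC)OC
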